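The constants were chosen freely.

Take a small charge of nucleophile and set it against an electrophile that also consumes itself. How much nucleophile brings the flask to its mark?

electrophile 20 mM; protic impurity 20.0 mM; time 4.0 min

- the concentration of nucleophile at which the part of the electrophile that has reacted at 4.0 min is just 70%, in mM

    nucleophile + acid set free ⇌ protonated nucleophile, settled at all times (K1 = 9900 M⁻¹)
    electrophile + acid set free → side product (k2 = 1.2 M⁻¹ s⁻¹)
    2 electrophile → self-condensation product (k3 = 0.13 M⁻¹ s⁻¹)
    nucleophile + protic impurity → quenched reagent (k4 = 0.096 M⁻¹ s⁻¹)
    electrophile + nucleophile → acid set free + target (k5 = 14 M⁻¹ s⁻¹)

Let a be the fraction of the electrophile charge left, and u its inverse, starting at 1. Self-condensation by itself makes u climb on a straight line, so freeze that slope. Multiply two, its rate constant, the charge and the run time: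

clock = 1.25

The mark needs u = 3.33. Call the rise of u that the start and the clock don't supply the surplus:

surplus = 1.09

Now let the nucleophile, a fraction x of the charge, supply it. Its half-life against the electrophile, 2.48 s, is far shorter than the run. The acid it sets free binds nucleophile strongly, since the balance constant times the charge is 198. So take a burst of x/2, with the step of electrophile and acid set free later freeing the protonated nucleophile, for a tally of two electrophile per nucleophile. Counting that tally at a near 1 gives x = 0.543, or 10.9 mM.

That is the weak link: a drop in a raises u by the drop over the product of its two end values. Weigh the burst at 1 and the slow remainder, from near 1 down to the mark, at the inverse of the mark: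

x = surplus / 5.50 = 0.197, which is 3.95 mM

The forecast says 3.2 mM, within 2.3 mM to 4.5 mM, lower than my number, holding that “each nucleophile removes close to two electrophiles over the run”.

The simulation gives 4.20 mM, or 0.210 of the charge, which is 1.31 times the forecast.

In this flask the target step had 70% of its turnover behind it by 0.400 min, with 24.6% of the electrophile used and the surplus at 0.202. Self-condensation and the step of electrophile with acid set free ran on, reaching half their turnover up to the asked time at 0.986 min and 1.38 min, and the surplus read 0.597 at 2.00 min; the flask with half the protic impurity and all other amounts as they are ends at 70.1%, a surplus of 1.09.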